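**Retrosynthetic overview**
1. Target 9 is cut at both ring–CH2 bonds: the methylene becomes the 1,1-dianion equivalent CH2(Bpin)2 (7), and each ring carbon, normally the nucleophilic centre of a β-diketone, becomes an enolonium equivalent (phenyliodonium ylides 3 and 6).
2. Ylides 3 and 6 come from acetylfilicinic acid 2 and butyrylfilicinic acid 5 with PhI(OAc)2.
3. 2 and 5 come from dearomatising gem-dimethylation of the acylphloroglucinols 1 and 4.
4. No ring is formed in the route: both six-membered rings are the benzene rings of 1 and 4; ring B (acetyl) is joined to the methylene first, ring A (butyryl) second, in one pot.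

Assumption: the target SMILES contains no stereocentre (the molecule is achiral), so there is no configuration to set; it is drawn in the enol tautomer given.

**Step 1**
Reactants: 1 2',4',6'-trihydroxyacetophenone
Product: 2 acetylfilicinic acid (2-acetyl-3,5-dihydroxy-6,6-dimethylcyclohexa-2,4-dien-1-one; free ring C–H at C4)
Conditions: NaOMe (3.0 equiv), MeI (2.2 equiv), MeOH, 0 °C to 23 °C, 16 h; then 1 M HCl
Reagents that add atoms: iodomethane, CI
Why: The phloroglucinol enolate is C-methylated at a free ring carbon and the mono-methyl enolate is methylated again at the same carbon (dearomatising gem-C-dimethylation of an acylphloroglucinol), so limiting MeI to about two equivalents stops at the filicinic acid stage; no stereocentre is formed.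

**Step 2**
Reactants: 2 acetylfilicinic acid
Product: 3 phenyliodonium ylide of acetylfilicinic acid (zwitterion: Ph–I+ on C4, negative charge on the C5 oxygen, delocalised over the C3–C5 dioxo unit)
Conditions: PhI(OAc)2 (1.05 equiv), CH2Cl2, 0 °C, 1 h; precipitate with Et2O/hexane, store at −20 °C
Reagents that add atoms: (diacetoxyiodo)benzene, CC(=O)OI(OC(C)=O)c1ccccc1
Why: The only enolic ring C–H (C4, between two oxygenated carbons) attacks trivalent iodine and two molecules of acetic acid are lost, giving the stabilised zwitterion (standard iodonium ylide formation from an acidic cyclic 1,3-dione), which turns this normally nucleophilic carbon into an enolonium equivalent.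

**Step 3**
Reactants: 4 1-(2,4,6-trihydroxyphenyl)butan-1-one
Product: 5 butyrylfilicinic acid (2-butanoyl-3,5-dihydroxy-6,6-dimethylcyclohexa-2,4-dien-1-one; free ring C–H at C4)
Conditions: NaOMe (3.0 equiv), MeI (2.2 equiv), MeOH, 0 °C to 23 °C, 16 h; then 1 M HCl
Reagents that add atoms: iodomethane, CI
Why: Same dearomatising gem-C-dimethylation of an acylphloroglucinol enolate as in step 1; no stereocentre is formed.

**Step 4**
Reactants: 5 butyrylfilicinic acid
Product: 6 phenyliodonium ylide of butyrylfilicinic acid (zwitterion: Ph–I+ on C4, negative charge on the C5 oxygen)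
Conditions: PhI(OAc)2 (1.05 equiv), CH2Cl2, 0 °C, 1 h; precipitate with Et2O/hexane, store at −20 °C
Reagents that add atoms: (diacetoxyiodo)benzene, CC(=O)OI(OC(C)=O)c1ccccc1
Why: Iodonium ylide formation at the single enolic C–H of an acidic cyclic 1,3-dione, as in step 2, gives the enolonium equivalent of ring A.

**Step 5**
Reactants: 3 phenyliodonium ylide of acetylfilicinic acid; 7 bis[(pinacolato)boryl]methane; 6 phenyliodonium ylide of butyrylfilicinic acid
Product: 9 albaspidin AB, via C4-borylmethyl acetylfilicinic acid 8 (not isolated)
Conditions: 7 (1.05 equiv), Pd[P(t-Bu)3]2 (5 mol%), 8 M aq KOH (5 equiv), degassed 1,4-dioxane, slow addition of 3 (1.0 equiv), 23 °C, 4 h; then 6 (1.4 equiv, in portions), aq KOH (4 equiv), 50 °C, 6 h; then 1 M HCl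
Reagents that add atoms: none
Why: Proposed new method: zerovalent palladium inserts into the C4–I bond of the trivalent-iodine ylide 3 much faster than into the PhI it releases, the hydroxide adduct of 7 transmetalates at 23 °C because the second boron stabilises the α-carbanion character (a methylene 1,1-dianion equivalent meeting an enolonium equivalent), and reductive elimination gives 8, whose remaining C–B bond transmetalates only on warming with more base, so that the second ylide 6 is then coupled selectively to give the unsymmetrical product with no β-hydrogen available for elimination; the closest known reactions are the Suzuki–Miyaura-type coupling of phenyliodonium ylides of cyclic 1,3-diones with boronic acids under Pd/P(t-Bu)3 at room temperature and the one-pot sequential Suzuki–Miyaura coupling of bis[(pinacolato)boryl]methane with two different aryl halides to give unsymmetrical diarylmethanes.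

**Compound list**
1 | 2',4',6'-trihydroxyacetophenone (phloroacetophenone) | CC(=O)c1c(O)cc(O)cc1O | starting material
2 | acetylfilicinic acid, 2-acetyl-3,5-dihydroxy-6,6-dimethylcyclohexa-2,4-dien-1-one | CC(=O)C1=C(O)C=C(O)C(C)(C)C1=O | intermediate
3 | C4-phenyliodonium ylide (zwitterion) of acetylfilicinic acid | CC(=O)C1=C(O)C([I+]c2ccccc2)=C([O-])C(C)(C)C1=O | intermediate
4 | 1-(2,4,6-trihydroxyphenyl)butan-1-one (phlorobutyrophenone) | CCCC(=O)c1c(O)cc(O)cc1O | starting material
5 | butyrylfilicinic acid, 2-butanoyl-3,5-dihydroxy-6,6-dimethylcyclohexa-2,4-dien-1-one | CCCC(=O)C1=C(O)C=C(O)C(C)(C)C1=O | intermediate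
6 | C4-phenyliodonium ylide (zwitterion) of butyrylfilicinic acid | CCCC(=O)C1=C(O)C([I+]c2ccccc2)=C([O-])C(C)(C)C1=O | intermediate
7 | bis[(pinacolato)boryl]methane, CH2(Bpin)2 | CC1(C)OB(CB2OC(C)(C)C(C)(C)O2)OC1(C)C | starting material
8 | 2-acetyl-3,5-dihydroxy-6,6-dimethyl-4-[(4,4,5,5-tetramethyl-1,3,2-dioxaborolan-2-yl)methyl]cyclohexa-2,4-dien-1-one | CC(=O)C1=C(O)C(CB2OC(C)(C)C(C)(C)O2)=C(O)C(C)(C)C1=O | intermediate
9 | albaspidin AB, 2-acetyl-4-[(5-butanoyl-2,6-dihydroxy-3,3-dimethyl-4-oxocyclohexa-1,5-dien-1-yl)methyl]-3,5-dihydroxy-6,6-dimethylcyclohexa-2,4-dien-1-one (achiral) | CCCC(=O)C1=C(O)C(CC2=C(O)C(C)(C)C(=O)C(C(C)=O)=C2O)=C(O)C(C)(C)C1=O | target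

**Step count and risks**
Total step count: 5. Longest linear sequence: 3 steps (1 → 2 → 3 → 9, or 4 → 5 → 6 → 9).

The three steps most likely to fail:

1. Step 5. The risks are a second coupling of 8 with 3 in the first stage (symmetrical dimer), competition of the released PhI for the C–B bond of 8 in the second stage, protodeboronation of 8, and chelation of palladium by the triketone units. Fallback (sets out from 2, comes back at 9): the methylene is first put on ring B with normal polarity and only the second ring–CH2 bond is made by the boron/iodonium coupling. 2 is C-alkylated at C4 with potassium (iodomethyl)trifluoroborate (KOH, H2O/acetone, 40 °C; the tetracoordinate boron cannot divert the enolate oxygen through an ate complex) to give potassium [(5-acetyl-2,6-dihydroxy-3,3-dimethyl-4-oxocyclohexa-1,5-dien-1-yl)methyl]trifluoroborate F1. F1 is isolated free of PhI and of any second boron group and is then cross-coupled with ylide 6 (Pd[P(t-Bu)3]2, K2CO3, THF/H2O, 45 °C) to give 9.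

2. Step 4. Ylide 6 has to survive 50 °C in aqueous base during the second stage of step 5, where iodonium ylides can rearrange or decompose. Fallback (sets out from 5, comes back at 9): ylide 6 is left out altogether. The first stage of step 5 is run alone and 8 is isolated by acidification and extraction. 8 is then oxidised at the C–B bond with NaBO3·4H2O in THF/H2O at 23 °C in the presence of 5 (2 equiv), giving 2-acetyl-3,5-dihydroxy-4-(hydroxymethyl)-6,6-dimethylcyclohexa-2,4-dien-1-one F2. F2 loses water in the mildly basic medium to the o-quinone methide 2-acetyl-3-hydroxy-6,6-dimethyl-4-methylidenecyclohex-2-ene-1,5-dione F3, and Michael addition of the enolate of 5 to F3 gives 9. The ring B–CH2 bond is still the one made from ylide 3 and 7; only the second bond is made with normal polarity.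

3. Step 1 (the same holds for step 3). The methylation gives a statistical mixture of mono-, gem-di-, tri- and tetramethylated products, and the yield of 2 after separation may be low. Fallback (sets out from 1, comes back at 2): 1 is C-acetylated (Ac2O, BF3·OEt2, 90 °C) to 2,4-diacetylphloroglucinol F4, which has only one ring C–H left. NaOMe/MeI can then only give 2,4-diacetyl-3,5-dihydroxy-6,6-dimethylcyclohexa-2,4-dien-1-one F5. Both acetyl groups are removed by retro-Friedel–Crafts deacylation (80% aq H2SO4, 100 °C) to filicinic acid F6, and one acetyl group is put back (Ac2O, BF3·OEt2, 60 °C) to give 2.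

**Further compounds**
F1 | step 5 | potassium [(5-acetyl-2,6-dihydroxy-3,3-dimethyl-4-oxocyclohexa-1,5-dien-1-yl)methyl]trifluoroborate | CC(=O)C1=C(O)C(C[B-](F)(F)F)=C(O)C(C)(C)C1=O.[K+]
F2 | step 4 | 2-acetyl-3,5-dihydroxy-4-(hydroxymethyl)-6,6-dimethylcyclohexa-2,4-dien-1-one | CC(=O)C1=C(O)C(CO)=C(O)C(C)(C)C1=O
F3 | step 4 | 2-acetyl-3-hydroxy-6,6-dimethyl-4-methylidenecyclohex-2-ene-1,5-dione (o-quinone methide) | CC(=O)C1=C(O)C(=C)C(=O)C(C)(C)C1=O
F4 | step 1 | 2,4-diacetylphloroglucinol | CC(=O)c1c(O)cc(O)c(C(C)=O)c1O
F5 | step 1 | 2,4-diacetyl-3,5-dihydroxy-6,6-dimethylcyclohexa-2,4-dien-1-one (diacetylfilicinic acid) | CC(=O)C1=C(O)C(C)(C)C(=O)C(C(C)=O)=C1O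
F6 | step 1 | filicinic acid, 3,5-dihydroxy-4,4-dimethylcyclohexa-2,5-dien-1-one | CC1(C)C(O)=CC(=O)C=C1O
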